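**Strategy.** Chain atoms are numbered from the ester oxygen (O–C1 to C18). The octadecyl chain carries no handle beyond C1, so its C5–C6 methylene–methylene link is built at the alkene oxidation level. Ruthenium-catalysed cross-metathesis joins hex-5-en-1-yl 2,3-dihydroxybenzoate (the catechol ring, the ester and C1–C5) to tetradec-1-ene (C6–C18) through a C5=C6 double bond, and hydrogenation in the same flask saturates it, so one operation delivers the saturated C18 ester. The feature exploited is that C5–C6 lies in an unbranched, stereochemically silent CH2 run remote from the benzene ring, where a transient alkene costs nothing; the free catechol and aryl ester ride through unprotected.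

Key step: step 2

Remark on the chemistry: the geometry of the C5=C6 alkene 5 is not controlled (E isomer drawn); both isomers converge on 6 on hydrogenation.

**Step 1**
Reactants: 1 2,3-dihydroxybenzoic acid; 2 6-bromohex-1-ene
Product: 3 hex-5-en-1-yl 2,3-dihydroxybenzoate
Conditions: KHCO3 (1.2 equiv), DMF, 50 °C, N2
Reagents that add atoms: none
Why: Carboxylate O-alkylation (SN2 esterification): hydrogencarbonate deprotonates only the CO2H (pKa about 3) and not the phenols, so the carboxylate is the sole competent nucleophile toward the primary bromide and the catechol stays free.

**Step 2**
Reactants: 3 hex-5-en-1-yl 2,3-dihydroxybenzoate; 4 tetradec-1-ene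
Product: 6 Gentiside E (octadecyl 2,3-dihydroxybenzoate), via octadec-5-en-1-yl 2,3-dihydroxybenzoate 5 (not isolated)
Conditions: 4 (3 equiv), Hoveyda–Grubbs II (3 mol%), 1,4-benzoquinone (10 mol%), EtOAc, 45 °C, Ar purge; then 10% Pd/C, H2 (1 atm), rt, same flask
Reagents that add atoms: none
Why: The Ru alkylidene exchanges the two terminal =CH2 groups by [2+2] cycloaddition/cycloreversion through ruthenacyclobutanes, so C5 of 3 and C1 of 4 become the C5=C6 double bond of 5 with loss of ethylene, and Pd/C–H2 then saturates that bond in the same flask. The closest known reaction type is cross-metathesis of two unhindered terminal alkenes telescoped with heterogeneous hydrogenation. No ring is closed and no stereocentre is formed; 5 should arise as an E/Z mixture, which is of no consequence because both isomers converge on 6. The step needs cross- over homo-coupling and retention of the double-bond position: the excess of 4 and the reversibility of the homodimerisations (ethylene swept out) should drive 3 into the cross product, while benzoquinone traps Ru–H species that would otherwise migrate the double bond and lead to C17/C19 homologues. Chemoselectivity rests on the substrate: the neutral catechol (no base present, 2-OH hydrogen-bonded to the ester C=O) should not displace chloride on Ru, and the aryl ester and catechol are inert to Pd/C–H2 at 1 atm. The hydrocarbon co-products (excess 4 and its homodimer) are saturated as well and are removed from the polar catechol ester by chromatography.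

**Compound list**
1 | 2,3-dihydroxybenzoic acid | O=C(O)c1cccc(O)c1O | starting material
2 | 6-bromohex-1-ene | C=CCCCCBr | starting material
3 | hex-5-en-1-yl 2,3-dihydroxybenzoate | C=CCCCCOC(=O)c1cccc(O)c1O | intermediate
4 | tetradec-1-ene | CCCCCCCCCCCCC=C | starting material
5 | octadec-5-en-1-yl 2,3-dihydroxybenzoate (E isomer drawn; Z isomer expected alongside; not isolated) | CCCCCCCCCCCC/C=C/CCCCOC(=O)c1cccc(O)c1O | intermediate
6 | Gentiside E (octadecyl 2,3-dihydroxybenzoate) | CCCCCCCCCCCCCCCCCCOC(=O)c1cccc(O)c1O | target

**Total step count:** 2
**Longest linear sequence:** 2 steps (1 → 3 → 6)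

**Steps most likely to fail** (the route has only two steps, so both are ranked)

1. Step 2. The processes at risk are deactivation of the ruthenium alkylidene by the free catechol (chelation or adventitious oxidation to an o-quinone), migration of the terminal double bonds before metathesis (chain-length homologues that cannot be separated from 6), and statistical homodimerisation of 3. The fallback forms the same C5–C6 bond directly at the alkane level by a palladium-catalysed alkyl–alkyl coupling on a protected substrate. It sets out from 1 and returns to the route at 6.
   - Carboxylate alkylation of 1 with 5-bromopent-1-ene (KHCO3, DMF, 50 °C) should give pent-4-en-1-yl 2,3-dihydroxybenzoate F1.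
   - Benzylation of both phenols (BnBr, K2CO3, DMF, 60 °C) should give pent-4-en-1-yl 2,3-bis(benzyloxy)benzoate F2.
   - Anti-Markovnikov hydroboration with 9-BBN (THF, rt) should place boron on the terminal carbon and give 5-(9-borabicyclo[3.3.1]nonan-9-yl)pentyl 2,3-bis(benzyloxy)benzoate F3, used in the flask.
   - B-alkyl Suzuki–Miyaura coupling of F3 with 1-bromotridecane (Pd(OAc)2, PCy3, K3PO4·H2O, THF, rt) should give octadecyl 2,3-bis(benzyloxy)benzoate F4.
   - Hydrogenolysis of both benzyl ethers (H2, 10% Pd/C, EtOAc, rt) should deliver 6.

2. Step 1. The process at risk is competing O-alkylation of the exposed 3-OH (or over-alkylation) alongside ester formation, leading to ether/ester mixtures. The fallback is a chemoselective Mitsunobu esterification, which activates the alcohol and not the acid. It sets out from 1 and returns to the route at 3: 1 is treated with hex-5-en-1-ol, PPh3 and DIAD (THF, 0 °C to rt). Only the carboxylic acid is acidic enough to be engaged rapidly by the alkoxyphosphonium intermediate, so 3 should form directly and no new intermediate is needed.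

**Further compounds**
F1 | step 2 | pent-4-en-1-yl 2,3-dihydroxybenzoate | C=CCCCOC(=O)c1cccc(O)c1O
F2 | step 2 | pent-4-en-1-yl 2,3-bis(benzyloxy)benzoate | C=CCCCOC(=O)c1cccc(OCc2ccccc2)c1OCc1ccccc1
F3 | step 2 | 5-(9-borabicyclo[3.3.1]nonan-9-yl)pentyl 2,3-bis(benzyloxy)benzoate | O=C(OCCCCCB1C2CCCC1CCC2)c1cccc(OCc2ccccc2)c1OCc1ccccc1
F4 | step 2 | octadecyl 2,3-bis(benzyloxy)benzoate | CCCCCCCCCCCCCCCCCCOC(=O)c1cccc(OCc2ccccc2)c1OCc1ccccc1
F0 | step 1 | none | none
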